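The route rests on disconnecting C6–C7 (germacrane numbering), the bond common to the ten-membered carbocycle and the butenolide. C6 is the lactone carbinol carbon next to the C4=C5 alkene, and C7 is the β-carbon of the C7=C11–C12(=O) lactone; an enal carbon (C6) and a (Z)-β-triflyloxy acrylate carbon (C7) are therefore joined by an intramolecular Nozaki–Hiyama–Kishi alkenylation. This one operation closes the ten-membered ring, sets C6 and, through the cis methyl ester, closes the butenolide. The precursor is an acyclic (E,E)-farnesane-type chain carrying the C3 acetate, the enal and the stereodefined enol triflate; epoxidation of C1=C10 then completes the target.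

Key step: step 12

Remark on numbering: germacrane numbering is used throughout (ring C1–C10, methyl C14 on C10, methyl C15 on C4, C12 = lactone carbonyl, C13 = acetoxymethyl carbon on C11); the target is the (1R,3S,6R,10R) isomer.
Assumption: compounds 1 and 9, (−)-Ipc2B(allyl), isopropenylmagnesium bromide and Comins' reagent are taken as purchasable.

Step 1
Reactants: 1 (E)-4,4-dimethoxy-2-methylbut-2-enal
Product: 2 (4S,5E)-7,7-dimethoxy-5-methylhepta-1,5-dien-4-ol
Conditions: (−)-Ipc2B(allyl) [from (+)-α-pinene], Et2O, −78 °C; then NaOH, H2O2, 0 °C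
Reagents that add atoms: (−)-B-allyldiisopinocampheylborane C=CCB([C@@H]1C[C@@H]2C[C@H]([C@H]1C)C2(C)C)[C@@H]1C[C@@H]2C[C@H]([C@H]1C)C2(C)C
Why: Brown asymmetric allylboration through a closed chair transition state, in which the isopinocampheyl groups derived from (+)-α-pinene direct the allyl group to the Si face of the aldehyde and so should give the (S)-carbinol that becomes C3 of the target.

Step 2
Reactants: 2 (4S,5E)-7,7-dimethoxy-5-methylhepta-1,5-dien-4-ol
Product: 3 triethyl{[(4S,5E)-7,7-dimethoxy-5-methylhepta-1,5-dien-4-yl]oxy}silane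
Conditions: Et3SiCl, imidazole, DMF, 0 °C
Reagents that add atoms: chlorotriethylsilane CC[Si](Cl)(CC)CC
Why: Standard silyl ether formation protects the C3 hydroxyl as a triethylsilyl ether that should survive the basic and oxidative steps ahead and leave later under the same mild acid as the acetal.

Step 3
Reactants: 3 triethyl{[(4S,5E)-7,7-dimethoxy-5-methylhepta-1,5-dien-4-yl]oxy}silane
Product: 5 (3S,4E)-6,6-dimethoxy-4-methyl-3-(triethylsilyloxy)hex-4-enal, via diol 4 (not isolated)
Conditions: OsO4 (2 mol %), NaIO4, 2,6-lutidine, dioxane/H2O (3:1), rt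
Reagents that add atoms: osmium tetroxide O=[Os](=O)(=O)=O; sodium periodate [Na+].[O-]I(=O)(=O)=O
Why: Lemieux–Johnson oxidative cleavage, in which the terminal vinyl group should be dihydroxylated much faster than the trisubstituted alkene (shielded by the silyl ether and deactivated by three allylic oxygens) and periodate then cleaves the diol without touching C3.

Step 4
Reactants: 5 (3S,4E)-6,6-dimethoxy-4-methyl-3-(triethylsilyloxy)hex-4-enal
Product: 6 (5S,6E)-8,8-dimethoxy-2,6-dimethyl-5-(triethylsilyloxy)octa-1,6-dien-3-ol (both C3 epimers)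
Conditions: isopropenylmagnesium bromide, THF, −78 °C; aq. NH4Cl
Reagents that add atoms: isopropenylmagnesium bromide C=C(C)[Mg]Br
Why: Grignard 1,2-addition to the aldehyde; the new carbinol centre forms as a mixture of epimers, which is of no consequence because it is destroyed in step 5.

Step 5
Reactants: 6 (5S,6E)-8,8-dimethoxy-2,6-dimethyl-5-(triethylsilyloxy)octa-1,6-dien-3-ol
Product: 8 (4E,7S,8E)-10,10-dimethoxy-4,8-dimethyl-7-(triethylsilyloxy)deca-4,8-dienal, via allyl vinyl ether 7 (not isolated)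
Conditions: ethyl vinyl ether (solvent), Pd(OAc)2 (5 mol %), 1,10-phenanthroline (5 mol %), rt; then toluene, 140 °C (sealed tube)
Reagents that add atoms: ethyl vinyl ether C=COCC
Why: Transfer vinylation followed by a Claisen rearrangement through a chair transition state with the carbinol substituent equatorial, which should give the E trisubstituted C1=C10 alkene, the C8–C9 bond and the C7 aldehyde from either epimer of 6.

Step 6
Reactants: 9 methyl 3-hydroxypropanoate
Product: 10 methyl 3-(triethylsilyloxy)propanoate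
Conditions: Et3SiCl, imidazole, CH2Cl2, 0 °C
Reagents that add atoms: chlorotriethylsilane CC[Si](Cl)(CC)CC
Why: Routine silylation of the primary alcohol gives the enolate precursor that supplies C11, C12 and C13.

Step 7
Reactants: 8 (4E,7S,8E)-10,10-dimethoxy-4,8-dimethyl-7-(triethylsilyloxy)deca-4,8-dienal; 10 methyl 3-(triethylsilyloxy)propanoate
Product: 11 methyl (6E,9S,10E)-3-hydroxy-12,12-dimethoxy-6,10-dimethyl-9-(triethylsilyloxy)-2-[(triethylsilyloxy)methyl]dodeca-6,10-dienoate (mixture at C2 and C3)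
Conditions: LiN(i-Pr)2, THF, −78 °C (10, 20 min); then 8, −78 °C; aq. NH4Cl
Reagents that add atoms: none
Why: Lithium enolate aldol addition; kept at −78 °C the β-silyloxy enolate should add to the aldehyde faster than it loses silanolate, and the two new centres (C7 and C11) form as a mixture that is erased in steps 8 and 9.

Step 8
Reactants: 11 methyl (6E,9S,10E)-3-hydroxy-12,12-dimethoxy-6,10-dimethyl-9-(triethylsilyloxy)-2-[(triethylsilyloxy)methyl]dodeca-6,10-dienoate
Product: 12 methyl (6E,9S,10E)-12,12-dimethoxy-6,10-dimethyl-3-oxo-9-(triethylsilyloxy)-2-[(triethylsilyloxy)methyl]dodeca-6,10-dienoate (C2 epimers)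
Conditions: Dess–Martin periodinane, NaHCO3, CH2Cl2, 0 °C to rt
Reagents that add atoms: none
Why: Dess–Martin oxidation of the secondary alcohol gives the β-keto ester under buffered, non-basic conditions that should leave the silyl ethers and the acetal intact.

Step 9
Reactants: 12 methyl (6E,9S,10E)-12,12-dimethoxy-6,10-dimethyl-3-oxo-9-(triethylsilyloxy)-2-[(triethylsilyloxy)methyl]dodeca-6,10-dienoate
Product: 13 methyl (2Z,6E,9S,10E)-12,12-dimethoxy-6,10-dimethyl-9-(triethylsilyloxy)-2-[(triethylsilyloxy)methyl]-3-[(trifluoromethylsulfonyl)oxy]dodeca-2,6,10-trienoate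
Conditions: LiN(SiMe3)2, THF, −78 °C; then Comins' reagent, −78 to 0 °C
Reagents that add atoms: Comins' reagent, N-(5-chloropyridin-2-yl)bis(trifluoromethanesulfonimide) FC(F)(F)S(=O)(=O)N(c1ccc(Cl)cn1)S(=O)(=O)C(F)(F)F
Why: Enol triflate formation; deprotonation at C11 gives the lithium-chelated enolate with the enolate oxygen cis to the ester, and O-sulfonylation of this chelate should fix the Z geometry (triflate cis to CO2Me, C8 cis to C13) that the lactonisation in step 12 needs.

Step 10
Reactants: 13 methyl (2Z,6E,9S,10E)-12,12-dimethoxy-6,10-dimethyl-9-(triethylsilyloxy)-2-[(triethylsilyloxy)methyl]-3-[(trifluoromethylsulfonyl)oxy]dodeca-2,6,10-trienoate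
Product: 14 methyl (2Z,6E,9S,10E)-9-hydroxy-2-(hydroxymethyl)-6,10-dimethyl-12-oxo-3-[(trifluoromethylsulfonyl)oxy]dodeca-2,6,10-trienoate
Conditions: AcOH/THF/H2O (3:1:1), rt
Reagents that add atoms: water O
Why: Mild acid hydrolysis should remove both triethylsilyl ethers and the dimethyl acetal in one operation, releasing the E enal as in the liberation of 4-hydroxy-2-enals from their acetals, with no effect on the enol triflate or on C3.

Step 11
Reactants: 14 methyl (2Z,6E,9S,10E)-9-hydroxy-2-(hydroxymethyl)-6,10-dimethyl-12-oxo-3-[(trifluoromethylsulfonyl)oxy]dodeca-2,6,10-trienoate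
Product: 15 methyl (2Z,6E,9S,10E)-9-acetoxy-2-(acetoxymethyl)-6,10-dimethyl-12-oxo-3-[(trifluoromethylsulfonyl)oxy]dodeca-2,6,10-trienoate
Conditions: Ac2O, pyridine, DMAP (cat.), CH2Cl2, 0 °C
Reagents that add atoms: acetic anhydride CC(=O)OC(C)=O
Why: Acylation of the C3 and C13 hydroxyls installs both acetates of the target with retention at C3.

Step 12
Reactants: 15 methyl (2Z,6E,9S,10E)-9-acetoxy-2-(acetoxymethyl)-6,10-dimethyl-12-oxo-3-[(trifluoromethylsulfonyl)oxy]dodeca-2,6,10-trienoate
Product: 17 (3S,6R)-3,13-diacetoxygermacra-1(10)E,4E,7(11)-trien-12,6-olide, via hydroxy ester 16 (not isolated)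
Conditions: CrCl2 (10 equiv), NiCl2 (0.1 equiv), degassed DMF, rt, 15 added by syringe pump to 0.002 M; then aq. NH4Cl, EtOAc; silica gel
Reagents that add atoms: none
Why: Zerovalent nickel (formed from NiCl2 and CrCl2) inserts into the C7–OTf bond, the alkenyl group passes to trivalent chromium, and this β-metallated acrylate adds 1,2 to the C6 enal, after which the chromium alkoxide acylates on the cis methyl ester and releases the butenolide. The closest known reaction type is the intramolecular Nozaki–Hiyama–Kishi coupling of alkenyl triflates or iodides with aldehydes, including its use with (Z)-β-halo acrylates to give butenolides directly. The ten-membered carbocycle closes by a 10-exo-trig addition to the carbonyl and the lactone by a 5-exo-trig acyl substitution. The new C6 stereocentre is controlled by C3: in a crown-like, product-like transition state the (E,E)-1,5-diene folds as in germacranolides, the C3 acetoxy group sits pseudo-equatorially, C14 and C15 lie on the same face and the chromium-bound carbonyl oxygen points outward, which should place the C6 oxygen α and give 6R. The step needs insertion into the enol triflate in preference to the two allylic acetates, secured by the far higher reactivity of the acyl-activated triflate toward nickel, and ring closure in preference to oligomerisation, secured by high dilution and by the Z geometry from step 9 that holds the ester cis to the new carbinol.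

Step 13
Reactants: 17 (3S,6R)-3,13-diacetoxygermacra-1(10)E,4E,7(11)-trien-12,6-olide
Product: 18 (1R,3S,6R,10R)-3,13-diacetoxy-1,10-epoxygermacra-4E,7(11)-dien-12,6-olide (CNP0294733.1)
Conditions: mCPBA (1.05 equiv), NaHCO3, CH2Cl2, 0 °C
Reagents that add atoms: 3-chloroperoxybenzoic acid OOC(=O)c1cccc(Cl)c1
Why: Prilezhaev epoxidation; C1=C10 is the only electron-rich alkene (C4=C5 lies between two acyloxy-bearing allylic carbons, C7=C11 is conjugated to the lactone), and attack on its exposed outer face in the crown conformer with C14 and C15 on the β face should give the 1β,10α (1R,10R) epoxide, as is usual for (E,E)-germacra-1(10),4-dienolides.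

Compound list
1 | (E)-4,4-dimethoxy-2-methylbut-2-enal | O=C/C(C)=C/C(OC)OC | starting material
2 | (4S,5E)-7,7-dimethoxy-5-methylhepta-1,5-dien-4-ol | C=CC[C@H](O)/C(C)=C/C(OC)OC | intermediate
3 | triethyl{[(4S,5E)-7,7-dimethoxy-5-methylhepta-1,5-dien-4-yl]oxy}silane | C=CC[C@H](O[Si](CC)(CC)CC)/C(C)=C/C(OC)OC | intermediate
4 | (4S,5E)-7,7-dimethoxy-5-methyl-4-(triethylsilyloxy)hept-5-ene-1,2-diol (both C2 epimers; not isolated) | OCC(O)C[C@H](O[Si](CC)(CC)CC)/C(C)=C/C(OC)OC | intermediate
5 | (3S,4E)-6,6-dimethoxy-4-methyl-3-(triethylsilyloxy)hex-4-enal | O=CC[C@H](O[Si](CC)(CC)CC)/C(C)=C/C(OC)OC | intermediate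
6 | (5S,6E)-8,8-dimethoxy-2,6-dimethyl-5-(triethylsilyloxy)octa-1,6-dien-3-ol (both C3 epimers) | C=C(C)C(O)C[C@H](O[Si](CC)(CC)CC)/C(C)=C/C(OC)OC | intermediate
7 | (5S,6E)-3-(ethenyloxy)-8,8-dimethoxy-2,6-dimethyl-5-(triethylsilyloxy)octa-1,6-diene (allyl vinyl ether; not isolated) | C=C(C)C(OC=C)C[C@H](O[Si](CC)(CC)CC)/C(C)=C/C(OC)OC | intermediate
8 | (4E,7S,8E)-10,10-dimethoxy-4,8-dimethyl-7-(triethylsilyloxy)deca-4,8-dienal | O=CCC/C(C)=C/C[C@H](O[Si](CC)(CC)CC)/C(C)=C/C(OC)OC | intermediate
9 | methyl 3-hydroxypropanoate | COC(=O)CCO | starting material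
10 | methyl 3-(triethylsilyloxy)propanoate | COC(=O)CCO[Si](CC)(CC)CC | intermediate
11 | methyl (6E,9S,10E)-3-hydroxy-12,12-dimethoxy-6,10-dimethyl-9-(triethylsilyloxy)-2-[(triethylsilyloxy)methyl]dodeca-6,10-dienoate (mixture at C2 and C3) | COC(=O)C(CO[Si](CC)(CC)CC)C(O)CC/C(C)=C/C[C@H](O[Si](CC)(CC)CC)/C(C)=C/C(OC)OC | intermediate
12 | methyl (6E,9S,10E)-12,12-dimethoxy-6,10-dimethyl-3-oxo-9-(triethylsilyloxy)-2-[(triethylsilyloxy)methyl]dodeca-6,10-dienoate (C2 epimers) | COC(=O)C(CO[Si](CC)(CC)CC)C(=O)CC/C(C)=C/C[C@H](O[Si](CC)(CC)CC)/C(C)=C/C(OC)OC | intermediate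
13 | methyl (2Z,6E,9S,10E)-12,12-dimethoxy-6,10-dimethyl-9-(triethylsilyloxy)-2-[(triethylsilyloxy)methyl]-3-[(trifluoromethylsulfonyl)oxy]dodeca-2,6,10-trienoate | COC(=O)/C(CO[Si](CC)(CC)CC)=C(\OS(=O)(=O)C(F)(F)F)CC/C(C)=C/C[C@H](O[Si](CC)(CC)CC)/C(C)=C/C(OC)OC | intermediate
14 | methyl (2Z,6E,9S,10E)-9-hydroxy-2-(hydroxymethyl)-6,10-dimethyl-12-oxo-3-[(trifluoromethylsulfonyl)oxy]dodeca-2,6,10-trienoate | COC(=O)/C(CO)=C(\OS(=O)(=O)C(F)(F)F)CC/C(C)=C/C[C@H](O)/C(C)=C/C=O | intermediate
15 | methyl (2Z,6E,9S,10E)-9-acetoxy-2-(acetoxymethyl)-6,10-dimethyl-12-oxo-3-[(trifluoromethylsulfonyl)oxy]dodeca-2,6,10-trienoate | COC(=O)/C(COC(C)=O)=C(\OS(=O)(=O)C(F)(F)F)CC/C(C)=C/C[C@H](OC(C)=O)/C(C)=C/C=O | intermediate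
16 | methyl (2Z)-3-acetoxy-2-[(2R,3E,5S,7E)-5-acetoxy-2-hydroxy-4,8-dimethylcyclodeca-3,7-dien-1-ylidene]propanoate (hydroxy ester; not isolated) | COC(=O)/C(COC(C)=O)=C1/CC/C(C)=C/C[C@H](OC(C)=O)/C(C)=C/[C@H]1O | intermediate
17 | (3S,6R)-3,13-diacetoxygermacra-1(10)E,4E,7(11)-trien-12,6-olide | CC(=O)OCC1=C2CC/C(C)=C/C[C@H](OC(C)=O)/C(C)=C/[C@H]2OC1=O | intermediate
18 | (1R,3S,6R,10R)-3,13-diacetoxy-1,10-epoxygermacra-4E,7(11)-dien-12,6-olide (CNP0294733.1) | CC(=O)OCC1=C2CC[C@@]3(C)O[C@@H]3C[C@H](OC(C)=O)/C(C)=C/[C@H]2OC1=O | target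

Total step count: 13. Longest linear sequence: 12 steps (1 → 2 → 3 → 5 → 6 → 8 → 11 → 12 → 13 → 14 → 15 → 17 → 18); step 6 is the side branch.

Steps most likely to fail

Step 12. Zerovalent nickel may insert into the allylic acetates, which would lose or scramble C3. The open chain may also oligomerise instead of closing, or the aldehyde faces may be poorly differentiated at C6. The fallback keeps the allylic oxygens as silyl ethers through the ring closure and acetylates afterwards. It sets out from 13: the dimethyl acetal alone is cleaved (Et3SiOTf, 2,4,6-collidine, CH2Cl2, then H2O) to give the bis-silyl enal F1. The same CrCl2/NiCl2 cyclisation at high dilution gives the bis-silyl hydroxy ester F2 (not isolated), which lactonises to the bis-silyl trienolide F3. HF·pyridine in THF/pyridine then gives the diol trienolide F4, and Ac2O/pyridine returns the route at 17.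

Step 13. The peracid may attack a minor ring conformer and so the wrong face of C1=C10, or may also epoxidise C4=C5. The fallback places the epoxide before ring closure under reagent control. It sets out from 13: Shi epoxidation (D-fructose-derived ketone, KHSO5, K2CO3 buffer, MeCN/dimethoxymethane, 0 °C) of the only electron-rich alkene should give the (1R,10R)-epoxy triflate F5. Buffered Bu4NF/AcOH removes the silyl groups to give the epoxy diol F6, Ac2O/pyridine gives the epoxy diacetate F7, and PPTS in acetone/H2O frees the epoxy enal F8. The CrCl2/NiCl2 cyclisation then gives the epoxy hydroxy ester F9 (not isolated), which lactonises directly to 18.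

Step 7. The β-silyloxy ester enolate may expel silanolate before it adds, giving methyl acrylate and losing the C13 oxygen. The fallback uses an alkoxide–enolate dianion whose β-oxygen cannot leave. It sets out from 9 and 8: 9 is doubly deprotonated (LiN(i-Pr)2, 2.2 equiv, THF, −78 to −40 °C) and added to 8 to give the dihydroxy ester F10. Selective silylation of the primary hydroxyl (Et3SiCl, 1.05 equiv, imidazole, CH2Cl2, −40 °C) returns the route at 11.

Further compounds
F1 | step 12 | methyl (2Z,6E,9S,10E)-6,10-dimethyl-12-oxo-9-(triethylsilyloxy)-2-[(triethylsilyloxy)methyl]-3-[(trifluoromethylsulfonyl)oxy]dodeca-2,6,10-trienoate | COC(=O)/C(CO[Si](CC)(CC)CC)=C(\OS(=O)(=O)C(F)(F)F)CC/C(C)=C/C[C@H](O[Si](CC)(CC)CC)/C(C)=C/C=O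
F2 | step 12 | methyl (2Z)-2-[(2R,3E,5S,7E)-2-hydroxy-4,8-dimethyl-5-(triethylsilyloxy)cyclodeca-3,7-dien-1-ylidene]-3-(triethylsilyloxy)propanoate | COC(=O)/C(CO[Si](CC)(CC)CC)=C1/CC/C(C)=C/C[C@H](O[Si](CC)(CC)CC)/C(C)=C/[C@H]1O
F3 | step 12 | (3S,6R)-3,13-bis(triethylsilyloxy)germacra-1(10)E,4E,7(11)-trien-12,6-olide | CC[Si](CC)(CC)OCC1=C2CC/C(C)=C/C[C@H](O[Si](CC)(CC)CC)/C(C)=C/[C@H]2OC1=O
F4 | step 12 | (3S,6R)-3,13-dihydroxygermacra-1(10)E,4E,7(11)-trien-12,6-olide | OCC1=C2CC/C(C)=C/C[C@H](O)/C(C)=C/[C@H]2OC1=O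
F5 | step 13 | methyl (2Z,6R,7R,9S,10E)-6,7-epoxy-12,12-dimethoxy-6,10-dimethyl-9-(triethylsilyloxy)-2-[(triethylsilyloxy)methyl]-3-[(trifluoromethylsulfonyl)oxy]dodeca-2,10-dienoate | COC(=O)/C(CO[Si](CC)(CC)CC)=C(\OS(=O)(=O)C(F)(F)F)CC[C@@]1(C)O[C@@H]1C[C@H](O[Si](CC)(CC)CC)/C(C)=C/C(OC)OC
F6 | step 13 | methyl (2Z,6R,7R,9S,10E)-6,7-epoxy-9-hydroxy-2-(hydroxymethyl)-12,12-dimethoxy-6,10-dimethyl-3-[(trifluoromethylsulfonyl)oxy]dodeca-2,10-dienoate | COC(=O)/C(CO)=C(\OS(=O)(=O)C(F)(F)F)CC[C@@]1(C)O[C@@H]1C[C@H](O)/C(C)=C/C(OC)OC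
F7 | step 13 | methyl (2Z,6R,7R,9S,10E)-9-acetoxy-2-(acetoxymethyl)-6,7-epoxy-12,12-dimethoxy-6,10-dimethyl-3-[(trifluoromethylsulfonyl)oxy]dodeca-2,10-dienoate | COC(=O)/C(COC(C)=O)=C(\OS(=O)(=O)C(F)(F)F)CC[C@@]1(C)O[C@@H]1C[C@H](OC(C)=O)/C(C)=C/C(OC)OC
F8 | step 13 | methyl (2Z,6R,7R,9S,10E)-9-acetoxy-2-(acetoxymethyl)-6,7-epoxy-6,10-dimethyl-12-oxo-3-[(trifluoromethylsulfonyl)oxy]dodeca-2,10-dienoate | COC(=O)/C(COC(C)=O)=C(\OS(=O)(=O)C(F)(F)F)CC[C@@]1(C)O[C@@H]1C[C@H](OC(C)=O)/C(C)=C/C=O
F9 | step 13 | methyl (2Z)-3-acetoxy-2-[(6R)-6-hydroxy-(1R,3S,10R)-3-acetoxy-1,10-epoxygermacr-4E-en-7-ylidene]propanoate (seco-lactone of 18) | COC(=O)/C(COC(C)=O)=C1/CC[C@@]2(C)O[C@@H]2C[C@H](OC(C)=O)/C(C)=C/[C@H]1O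
F10 | step 7 | methyl (6E,9S,10E)-3-hydroxy-2-(hydroxymethyl)-12,12-dimethoxy-6,10-dimethyl-9-(triethylsilyloxy)dodeca-6,10-dienoate (mixture at C2 and C3) | COC(=O)C(CO)C(O)CC/C(C)=C/C[C@H](O[Si](CC)(CC)CC)/C(C)=C/C(OC)OC
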